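A neighbour of Wednesday's, kept at 35 °C with the same charge and the same 25 s, is the kind of flask I want to answer without integrating anything, so I look for a number with no clock in it.

| setting | Wednesday's | Sunday's | Thursday's |
|---|---|---|---|
| J | 0.20 mM | 0.20 mM | 0.20 mM |
| temperature | 20 °C | 40 °C | 0 °C |
| time | 25 s | 25 s | 25 s |

    X ⇌ Q (K1 = 0.47, k1 = 0.055 s⁻¹, Ea1 = 70.0 kJ mol⁻¹, ΔH1 = −90.0 kJ mol⁻¹)
    L ⇌ D (K2 = 3.0, k2 = 0.091 s⁻¹, Ea2 = 77.0 kJ mol⁻¹, ΔH2 = −13.0 kJ mol⁻¹)
    Q ⇌ J (k3 = 0.022 s⁻¹, Ea3 = 70.0 kJ mol⁻¹)
    L ⇌ X (K4 = 0.58, k4 = 0.68 s⁻¹, Ea4 = 67.0 kJ mol⁻¹, ΔH4 = 18.0 kJ mol⁻¹)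
    J ⇌ Z (K5 = 2.9, k5 = 0.13 s⁻¹, Ea5 = 81.0 kJ mol⁻¹, ΔH5 = −17.0 kJ mol⁻¹)
    J ⇌ L (K6 = 11, k6 = 0.094 s⁻¹, Ea6 = 86.0 kJ mol⁻¹, ΔH6 = 60.0 kJ mol⁻¹)
    (constants at 20 °C)

- the constants hold at 20 °C; other temperatures follow from the activation energies and enthalpies

- the flask with the highest amount of L, in percent of the J charged ("all alike" if they lie within 1.5 percentage points) (Wednesday's / Sunday's / Thursday's / all alike)
- final L, as a percentage of the J charged, in Wednesday's
- final L, as a percentage of the J charged, in Sunday's
- final L, as a percentage of the J charged, in Thursday's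

If I divide each step's forward rate by its back rate and set the quotient to one, time drops out and the constants give every concentration relative to c_L. At 20 °C, with L weighing one, D weighs 3.0, X 0.58, Q 0.273, J 0.0909 and Z 0.264. So the balance share of L, the fraction of the charge standing as L when every step's forward and back rates are equal, is 19.2%. It is the answer under thermodynamic control, and the ladder of single-step half-lives tells me how long each pair of species takes by itself, not how long the coupled flask takes.

In Wednesday's, L⇌X relaxes with a half-life of 0.374 s, so c_X follows c_L from the first seconds. J⇌Z and X⇌Q follow at 3.96 s and 4.03 s, L⇌D at 5.71 s, and Q⇌J is the longest rung at 7.88 s. That rung is shorter than 25 s, but the steps are chained, so this does not show that Wednesday's reaches balance, and I take the balance share for Wednesday's L as an estimate and no more.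

In Sunday's, the L⇌D rung shrinks to 0.690 s, and the shifted constants give a share of 24.0%, which is 4.8 percentage points above Wednesday's.

In Thursday's, the same rung stretches to 62.8 s, longer than 25 s, so I do not expect this flask at balance and my reckoning grows weak. Its share is 8.80%. J kept at its full charge would supply 13.3% as L after X takes its part, more than that share, but J falls. I therefore say a little under the share, and I name Sunday's as the highest.

The forecast also names Sunday's, with 18.7% for Wednesday's, 24.1% for Sunday's and 8.4% for Thursday's, which it calls a flask where “the system is kinetically limited”. Its Wednesday's figure stands a little lower than my share.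

The simulation gives Sunday's, with 18.7% in Wednesday's, 24.0% in Sunday's and 8.40% in Thursday's, so the forecast held. But the computed number hides what the flask is doing. In Wednesday's, L reads 19.0% at 12.5 s and 18.7% at 25.0 s, while Z goes from 34.1% to 28.0% and D from 14.5% to 27.9%. At 25.0 s, with each step taken net, L is made at 0.939 of the rate at which it is used up, the slowest mode of the whole flask has a half-life of 30.6 s, and D goes on to 57.5% by 250 s, so Wednesday's L stands 0.50 points under its share while the flask is still short of balance.

For the neighbour at 35 °C, the shifted constants give a share of 23.3%. The computed L there is 23.2%.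

The numbers of this flask were set for the occasion; the run is a simulation.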